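The oak run, with more X per litre than the cedar run, levels off at the same composition, so for the next flask I read the end state first and then ask how soon it comes.

| flask | X | Q | Z | remark | time |
|---|---|---|---|---|---|
| cedar | 0.20 M | 1 equiv | 5 equiv | run made earlier |  |
| oak | 0.30 M | 1 equiv | 5 equiv | run made earlier |  |
| flask | 0.40 M | 1.00 equiv | 5.00 equiv |  | 15 min |

| run | time / min | D / % | X / % |
|---|---|---|---|
| cedar | 1.00 | 62.0 | 30.8 |
| cedar | 3.00 | 69.9 | 17.1 |
| cedar | 6.00 | 70.5 | 14.4 |
| cedar | 10.0 | 73.5 | 13.9 |
| oak | 2.50 | 71.9 | 16.5 |
| oak | 5.00 | 70.9 | 13.4 |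
| oak | 6.00 | 70.6 | 15.8 |
| oak | 10.0 | 70.9 | 13.3 |

(scatter of a reading: 1 percentage point)

1. equivalents of Q to X, everything else as given, that leave most D at 15 min
2. the amount of D then, in percent of the X charged
3. the amount of D with the amounts as given

- the numbers in the tables scatter with a standard deviation of 1 percentage point

From 6.00 min in cedar and 5.00 min in oak, D averages 71.3% and X 14.2%. That leaves 14.6%, which I take as the doubly exchanged complex. Q taken up then comes to 100% of the X charged, about what 1 equiv supplies, so I read these plateaus as a stop on spent Q, the limiting reagent.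

As a simplification of my own I count both exchanges as one-way, and time then drops out of the reckoning: with x the fraction of X left, D as a fraction is x^s minus x, over one minus s. Iterating from 0.209 through 0.139, the plateau gives s = 0.148, the selectivity factor, the rate constant of the second exchange over that of the first.

This curve peaks at x = 10.6%, with D at 71.8%, which takes 1.07 equiv of Q. The gain over the plateau is 0.50 points, smaller than the scatter of 1 point. Time is no concern, since the flask has 15 min, longer than the 6.00 min cedar needed, at a higher [X]. So I charge 1.07 equiv and change nothing else.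

The forecast, reasoning “so the reaction is at equilibrium”, gives 1.01 equiv, 71.3% and 71.1%.

The flask gives 1.06 equiv, 70.2% and, as charged, 69.9%.

    X + Q ⇌ Z + D (K = 5.47, k = 0.240 M⁻¹ s⁻¹)
    X → E (k = 3.39 × 10⁻⁵ s⁻¹)
    Z → G (k = 0.100 s⁻¹)
    D + Q ⇌ Z + J (K = 0.553, k = 0.0331 M⁻¹ s⁻¹)

Both exchanges are reversible in this scheme, whereas my curve counts them as one-way. At 15.0 min the flask holds X at 14.5%, and the curve with s puts D at 71.2% against 69.9% found. A neighbouring flask, the same but charged 0.600 equiv of Q, ends with 0% of its Q and X at 42.6%. For that X the curve puts D at 53.5%, and the neighbouring flask holds 52.2%.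

Readings and results come from a simulation with constants of no real substance.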